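## Retrosynthetic overview

1. Target ⇐ ketal hydrolysis ⇐ Stille coupling of a core vinylstannane (already carrying the upper amide) with a (2E,4E)-5-bromopentadienamide of 2-amino-3-hydroxycyclopentenone.
2. Vinylstannane ⇐ anti-selective addition of (E)-Bu3SnCH=CHLi to an epoxy quinone monoketal; upper amide ⇐ N-acylation of the Boc-carbamate with the dienoyl chloride.
3. Epoxy monoketal ⇐ catalytic asymmetric phase-transfer epoxidation ⇐ oxidative dearomatisation of N-Boc-2,5-dimethoxyaniline.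
4. Upper acid ⇐ Wittig/HWE extension of (R)-2-methylhexanal ⇐ (R)-Roche ester ⇐ ene-reductase reduction of methyl 2-(hydroxymethyl)acrylate.
5. Rings: the six-membered carbocycle comes from the arene (dearomatised first), the oxirane is formed second, and the cyclopentenone ring is bought as cyclopentane-1,3-dione.

Assumption: the facial sense of the phase-transfer epoxidation is taken from the pseudoenantiomer relationship (the cinchonidinium salt is understood to give the antipodal epoxide series), so the cinchoninium salt is used and the configuration of 17 is confirmed chiroptically before going on.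

## Route

### Upper side chain

**Step 1**
Reactants: 1 methyl 2-(hydroxymethyl)prop-2-enoate
Product: 2 methyl (2R)-3-hydroxy-2-methylpropanoate
Conditions: ene-reductase (Old Yellow Enzyme family), NAD+ (cat.), formate dehydrogenase, HCO2Na, Tris-HCl buffer pH 7.5, 30 °C
Reagents that add atoms: none
Why: Ene-reductase asymmetric C=C reduction, in which flavin hydride adds to the CH2 terminus and an active-site tyrosine protonates C2 on the opposite face of the bound acrylate, sets the first stereocentre as R (typically >98% ee) while formate dehydrogenase recycles NADH.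

**Step 2**
Reactants: 2 methyl (2R)-3-hydroxy-2-methylpropanoate
Product: 3 methyl (2R)-2-methyl-3-[(4-methylbenzenesulfonyl)oxy]propanoate
Conditions: TsCl, pyridine, CH2Cl2, 0 °C
Reagents that add atoms: 4-methylbenzenesulfonyl chloride, Cc1ccc(cc1)S(Cl)(=O)=O
Why: O-sulfonylation of the primary alcohol at low temperature activates that arm without touching the stereocentre or causing β-elimination.

**Step 3**
Reactants: 3 methyl (2R)-2-methyl-3-[(4-methylbenzenesulfonyl)oxy]propanoate
Product: 4 (2S)-3-hydroxy-2-methylpropyl 4-methylbenzenesulfonate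
Conditions: i-Bu2AlH (2.5 equiv), CH2Cl2, −78 → −20 °C; aq. potassium sodium tartrate work-up
Reagents that add atoms: none
Why: Hydride reduction of the ester to the primary alcohol leaves the sulfonate intact and removes the ester before any organometallic step, so elimination/conjugate-addition racemisation is excluded (the label becomes S by CIP only).

**Step 4**
Reactants: 4 (2S)-3-hydroxy-2-methylpropyl 4-methylbenzenesulfonate
Product: 5 (2R)-2-methylhexan-1-ol
Conditions: n-PrMgBr (3.5 equiv), Li2CuCl4 (5 mol%), THF, −78 → 0 °C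
Reagents that add atoms: n-propylmagnesium bromide, CCC[Mg]Br
Why: Copper-catalysed (Kochi-type) sp3–sp3 cross-coupling of the primary tosylate on the in situ magnesium alkoxide forms the bond at CH2, so the stereocentre is untouched and is now labelled R.

**Step 5**
Reactants: 5 (2R)-2-methylhexan-1-ol
Product: 7 ethyl (2E,4R)-2,4-dimethyloct-2-enoate, via (2R)-2-methylhexanal 6 (not isolated)
Conditions: TEMPO (10 mol%), PhI(OAc)2, CH2Cl2, rt; then Ph3P=C(Me)CO2Et, rt → 40 °C
Reagents that add atoms: ethyl 2-(triphenylphosphoranylidene)propanoate, CCOC(=O)C(C)=P(c1ccccc1)(c1ccccc1)c1ccccc1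
Why: Oxoammonium oxidation gives the epimerisable α-branched aldehyde under non-basic conditions and the stabilised ylide traps it at once in an E-selective Wittig olefination.

**Step 6**
Reactants: 7 ethyl (2E,4R)-2,4-dimethyloct-2-enoate
Product: 8 (2E,4R)-2,4-dimethyloct-2-en-1-ol
Conditions: i-Bu2AlH (2.2 equiv), CH2Cl2, −78 °C; aq. potassium sodium tartrate work-up
Reagents that add atoms: none
Why: 1,2-Hydride reduction of the enoate gives the allylic alcohol without touching the trisubstituted alkene or the allylic stereocentre.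

**Step 7**
Reactants: 8 (2E,4R)-2,4-dimethyloct-2-en-1-ol
Product: 9 (2E,4R)-2,4-dimethyloct-2-enal
Conditions: MnO2 (15 equiv), CH2Cl2, rt
Reagents that add atoms: none
Why: Selective allylic oxidation with MnO2 stops at the enal and does not isomerise the alkene.

**Step 8**
Reactants: 9 (2E,4R)-2,4-dimethyloct-2-enal
Product: 10 ethyl (2E,4E,6R)-4,6-dimethyldeca-2,4-dienoate
Conditions: (EtO)2P(O)CH2CO2Et, LiCl, DBU, MeCN, 0 °C → rt
Reagents that add atoms: triethyl phosphonoacetate, CCOC(=O)CP(=O)(OCC)OCC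
Why: Masamune–Roush Horner–Wadsworth–Emmons olefination is E-selective and mild enough that the γ-stereocentre is not deprotonated.

**Step 9**
Reactants: 10 ethyl (2E,4E,6R)-4,6-dimethyldeca-2,4-dienoate
Product: 11 (2E,4E,6R)-4,6-dimethyldeca-2,4-dienoic acid
Conditions: LiOH·H2O, THF/MeOH/H2O, rt; then 1 M HCl to pH 3
Reagents that add atoms: lithium hydroxide, [Li+].[OH-]
Why: Ester saponification proceeds without isomerising the diene or the remote stereocentre.

**Step 10**
Reactants: 11 (2E,4E,6R)-4,6-dimethyldeca-2,4-dienoic acid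
Product: 12 (2E,4E,6R)-4,6-dimethyldeca-2,4-dienoyl chloride
Conditions: (COCl)2, DMF (cat.), CH2Cl2, 0 °C → rt; evaporate, use crude
Reagents that add atoms: oxalyl chloride, ClC(=O)C(Cl)=O
Why: Vilsmeier-type acid chloride formation under neutral conditions gives the acylating agent for the weakly nucleophilic carbamate nitrogen.

### Core

**Step 11**
Reactants: 13 2,5-dimethoxyaniline
Product: 14 tert-butyl N-(2,5-dimethoxyphenyl)carbamate
Conditions: Boc2O, THF, reflux
Reagents that add atoms: di-tert-butyl dicarbonate, CC(C)(C)OC(=O)OC(=O)OC(C)(C)C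
Why: Carbamate formation on the aniline gives a crystalline, oxidisable anilide whose nitrogen can later be acylated and unmasked.

**Step 12**
Reactants: 14 tert-butyl N-(2,5-dimethoxyphenyl)carbamate
Product: 16 tert-butyl N-(6,6-dimethoxy-3-oxocyclohexa-1,4-dien-1-yl)carbamate, via quinone imine ketal 15 (not isolated)
Conditions: PhI(OAc)2, MeOH, 0 °C → rt; aq. NaHCO3 work-up
Reagents that add atoms: methanol, CO; water, O
Why: Hypervalent-iodine oxidative dearomatisation adds methanol at the methoxy-bearing carbon next to nitrogen, and hydrolysis of the remaining vinylogous imidate on work-up unmasks the enone of the quinone monoketal.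

**Step 13**
Reactants: 16 tert-butyl N-(6,6-dimethoxy-3-oxocyclohexa-1,4-dien-1-yl)carbamate
Product: 17 tert-butyl N-[(1S,6R)-2,2-dimethoxy-5-oxo-7-oxabicyclo[4.1.0]hept-3-en-3-yl]carbamate
Conditions: t-BuOOH, NaOH (aq), N-benzylcinchoninium chloride (10 mol%), toluene, 0 °C → rt; recrystallise to >99% ee
Reagents that add atoms: tert-butyl hydroperoxide, CC(C)(C)OO
Why: Weitz–Scheffer epoxidation under chiral phase-transfer catalysis delivers tert-butylperoxide as a cinchoninium ion pair to one enantiotopic face of the unsubstituted enone double bond (the other alkene is a deactivated vinylogous carbamate), setting both oxirane centres.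

**Step 14**
Reactants: 17 tert-butyl N-[(1S,6R)-2,2-dimethoxy-5-oxo-7-oxabicyclo[4.1.0]hept-3-en-3-yl]carbamate; 12 (2E,4E,6R)-4,6-dimethyldeca-2,4-dienoyl chloride
Product: 18 tert-butyl N-[(2E,4E,6R)-4,6-dimethyldeca-2,4-dienoyl]-N-[(1S,6R)-2,2-dimethoxy-5-oxo-7-oxabicyclo[4.1.0]hept-3-en-3-yl]carbamate
Conditions: LiOt-Bu (1.1 equiv), THF, −78 → 0 °C; then 12
Reagents that add atoms: none
Why: N-acylation of the lithium salt of the vinylogous carbamate with the acid chloride forms the imide without disturbing the epoxide or ketal.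

**Step 15**
Reactants: 18 tert-butyl N-[(2E,4E,6R)-4,6-dimethyldeca-2,4-dienoyl]-N-[(1S,6R)-2,2-dimethoxy-5-oxo-7-oxabicyclo[4.1.0]hept-3-en-3-yl]carbamate
Product: 19 (2E,4E,6R)-N-[(1S,6R)-2,2-dimethoxy-5-oxo-7-oxabicyclo[4.1.0]hept-3-en-3-yl]-4,6-dimethyldeca-2,4-dienamide
Conditions: TFA, CH2Cl2, 0 °C
Reagents that add atoms: none
Why: Acidolysis removes the Boc group from the imide rapidly, while the ketal and epoxide, both deactivated by neighbouring electron-withdrawing groups, survive anhydrous acid.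

**Step 16**
Reactants: 19 (2E,4E,6R)-N-[(1S,6R)-2,2-dimethoxy-5-oxo-7-oxabicyclo[4.1.0]hept-3-en-3-yl]-4,6-dimethyldeca-2,4-dienamide
Product: 20 (2E,4E,6R)-N-[(1S,5R,6R)-5-hydroxy-2,2-dimethoxy-5-[(E)-2-(tributylstannyl)ethenyl]-7-oxabicyclo[4.1.0]hept-3-en-3-yl]-4,6-dimethyldeca-2,4-dienamide
Conditions: (E)-Bu3SnCH=CHSnBu3 (3.3 equiv), n-BuLi (3.0 equiv), THF, −78 °C, 1 h; then 19, −78 °C; quench H2O
Reagents that add atoms: (E)-1,2-bis(tributylstannyl)ethene, CCCC[Sn](CCCC)(CCCC)/C=C/[Sn](CCCC)(CCCC)CCCC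
Why: Tin–lithium exchange gives the E-vinyllithium (one equivalent is spent on the amide N–H), whose 1,2-addition to the ketone occurs on the face anti to the oxirane oxygen under substrate control, placing the new hydroxyl syn to the epoxide.

### Lower side chain

**Step 17**
Reactants: 21 glutaconaldehyde potassium salt (potassium (1E,3E)-5-oxopenta-1,3-dien-1-olate)
Product: 22 (2E,4E)-5-bromopenta-2,4-dienal
Conditions: PPh3, Br2, CH2Cl2, 0 °C; then 21, 0 °C → rt
Reagents that add atoms: bromine, BrBr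
Why: Deoxybromination of the enolate through its O-phosphonium salt (addition–elimination by bromide) gives the thermodynamically favoured E,E-bromodienal.

**Step 18**
Reactants: 22 (2E,4E)-5-bromopenta-2,4-dienal
Product: 23 (2E,4E)-5-bromopenta-2,4-dienoic acid
Conditions: NaClO2, NaH2PO4, 2-methylbut-2-ene, t-BuOH/H2O, rt
Reagents that add atoms: sodium chlorite, [Na+].[O-]Cl=O
Why: Pinnick oxidation converts the enal to the acid without touching the vinyl bromide or the diene geometry.

**Step 19**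
Reactants: 23 (2E,4E)-5-bromopenta-2,4-dienoic acid
Product: 24 (2E,4E)-5-bromopenta-2,4-dienoyl chloride
Conditions: (COCl)2, DMF (cat.), CH2Cl2, 0 °C → rt; evaporate, use crude
Reagents that add atoms: oxalyl chloride, ClC(=O)C(Cl)=O
Why: Vilsmeier-type acid chloride formation activates the acid for acylation of the poorly nucleophilic amino-enone.

**Step 20**
Reactants: 25 cyclopentane-1,3-dione
Product: 26 2-nitrocyclopentane-1,3-dione (enol form 3-hydroxy-2-nitrocyclopent-2-en-1-one)
Conditions: fuming HNO3, AcOH, 0 °C → rt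
Reagents that add atoms: nitric acid, O[N+](=O)[O-]
Why: Electrophilic nitration of the fully enolised 1,3-dione occurs only at the nucleophilic C2.

**Step 21**
Reactants: 26 2-nitrocyclopentane-1,3-dione
Product: 27 2-amino-3-hydroxycyclopent-2-en-1-one hydrochloride
Conditions: H2 (1 atm), 10% Pd/C, MeOH, conc. HCl (1.1 equiv), rt
Reagents that add atoms: hydrogen chloride, Cl
Why: Catalytic hydrogenation reduces nitro to amine and the acid traps the air-sensitive amino-enone as its stable hydrochloride.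

**Step 22**
Reactants: 24 (2E,4E)-5-bromopenta-2,4-dienoyl chloride; 27 2-amino-3-hydroxycyclopent-2-en-1-one hydrochloride
Product: 28 (2E,4E)-5-bromo-N-(2-hydroxy-5-oxocyclopent-1-en-1-yl)penta-2,4-dienamide
Conditions: pyridine, CH2Cl2, 0 °C → rt; 1 M HCl work-up
Reagents that add atoms: none
Why: Schotten–Baumann-type acylation gives the thermodynamically preferred N-acyl vinylogous acid (any O-acyl product transfers to nitrogen).

### Endgame

**Step 23**
Reactants: 20 the core vinylstannane; 28 (2E,4E)-5-bromo-N-(2-hydroxy-5-oxocyclopent-1-en-1-yl)penta-2,4-dienamide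
Product: 29 (2E,4E,6R)-N-[(1S,5S,6R)-5-hydroxy-5-[(1E,3E,5E)-7-[(2-hydroxy-5-oxocyclopent-1-en-1-yl)amino]-7-oxohepta-1,3,5-trien-1-yl]-2,2-dimethoxy-7-oxabicyclo[4.1.0]hept-3-en-3-yl]-4,6-dimethyldeca-2,4-dienamide
Conditions: PdCl2(MeCN)2 (10 mol%), DMF, rt, dark, argon
Reagents that add atoms: none
Why: Ligand-free Stille cross-coupling (divalent palladium precatalyst reduced in situ to zerovalent palladium) joins vinylstannane and bromodiene with retention of both alkene geometries and tolerates the free hydroxyl, epoxide and enol.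

**Step 24**
Reactants: 29 the dimethyl ketal of the target
Product: 30 the target, (2E,4E,6R)-N-[(1S,5S,6R)-5-hydroxy-5-[(1E,3E,5E)-7-[(2-hydroxy-5-oxocyclopent-1-en-1-yl)amino]-7-oxohepta-1,3,5-trien-1-yl]-2-oxo-7-oxabicyclo[4.1.0]hept-3-en-3-yl]-4,6-dimethyldeca-2,4-dienamide
Conditions: montmorillonite K10 (moist), CH2Cl2, rt
Reagents that add atoms: water, O
Why: Mild solid-acid ketal hydrolysis unmasks the ketone without opening the epoxide or ionising the tertiary allylic alcohol.

## Compound list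

1 | methyl 2-(hydroxymethyl)prop-2-enoate | C=C(CO)C(=O)OC | starting material
2 | methyl (2R)-3-hydroxy-2-methylpropanoate | OC[C@@H](C)C(=O)OC | intermediate
3 | methyl (2R)-2-methyl-3-[(4-methylbenzenesulfonyl)oxy]propanoate | Cc1ccc(cc1)S(=O)(=O)OC[C@@H](C)C(=O)OC | intermediate
4 | (2S)-3-hydroxy-2-methylpropyl 4-methylbenzenesulfonate | Cc1ccc(cc1)S(=O)(=O)OC[C@@H](C)CO | intermediate
5 | (2R)-2-methylhexan-1-ol | CCCC[C@@H](C)CO | intermediate
6 | (2R)-2-methylhexanal | CCCC[C@@H](C)C=O | intermediate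
7 | ethyl (2E,4R)-2,4-dimethyloct-2-enoate | CCCC[C@@H](C)/C=C(C)/C(=O)OCC | intermediate
8 | (2E,4R)-2,4-dimethyloct-2-en-1-ol | CCCC[C@@H](C)/C=C(C)/CO | intermediate
9 | (2E,4R)-2,4-dimethyloct-2-enal | CCCC[C@@H](C)/C=C(C)/C=O | intermediate
10 | ethyl (2E,4E,6R)-4,6-dimethyldeca-2,4-dienoate | CCCC[C@@H](C)/C=C(C)/C=C/C(=O)OCC | intermediate
11 | (2E,4E,6R)-4,6-dimethyldeca-2,4-dienoic acid | CCCC[C@@H](C)/C=C(C)/C=C/C(=O)O | intermediate
12 | (2E,4E,6R)-4,6-dimethyldeca-2,4-dienoyl chloride | CCCC[C@@H](C)/C=C(C)/C=C/C(=O)Cl | intermediate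
13 | 2,5-dimethoxyaniline | COc1ccc(OC)c(N)c1 | starting material
14 | tert-butyl N-(2,5-dimethoxyphenyl)carbamate | COc1ccc(OC)c(NC(=O)OC(C)(C)C)c1 | intermediate
15 | tert-butyl N-(3,6,6-trimethoxycyclohexa-2,4-dien-1-ylidene)carbamate (quinone imine ketal) | CC(C)(C)OC(=O)N=C1C=C(OC)C=CC1(OC)OC | intermediate
16 | tert-butyl N-(6,6-dimethoxy-3-oxocyclohexa-1,4-dien-1-yl)carbamate | CC(C)(C)OC(=O)NC1=CC(=O)C=CC1(OC)OC | intermediate
17 | tert-butyl N-[(1S,6R)-2,2-dimethoxy-5-oxo-7-oxabicyclo[4.1.0]hept-3-en-3-yl]carbamate | CC(C)(C)OC(=O)NC1=CC(=O)[C@@H]2O[C@@H]2C1(OC)OC | intermediate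
18 | tert-butyl N-[(2E,4E,6R)-4,6-dimethyldeca-2,4-dienoyl]-N-[(1S,6R)-2,2-dimethoxy-5-oxo-7-oxabicyclo[4.1.0]hept-3-en-3-yl]carbamate | CCCC[C@@H](C)/C=C(C)/C=C/C(=O)N(C(=O)OC(C)(C)C)C1=CC(=O)[C@@H]2O[C@@H]2C1(OC)OC | intermediate
19 | (2E,4E,6R)-N-[(1S,6R)-2,2-dimethoxy-5-oxo-7-oxabicyclo[4.1.0]hept-3-en-3-yl]-4,6-dimethyldeca-2,4-dienamide | CCCC[C@@H](C)/C=C(C)/C=C/C(=O)NC1=CC(=O)[C@@H]2O[C@@H]2C1(OC)OC | intermediate
20 | (2E,4E,6R)-N-[(1S,5R,6R)-5-hydroxy-2,2-dimethoxy-5-[(E)-2-(tributylstannyl)ethenyl]-7-oxabicyclo[4.1.0]hept-3-en-3-yl]-4,6-dimethyldeca-2,4-dienamide | CCCC[C@@H](C)/C=C(C)/C=C/C(=O)NC1=C[C@@](O)(/C=C/[Sn](CCCC)(CCCC)CCCC)[C@@H]2O[C@@H]2C1(OC)OC | intermediate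
21 | glutaconaldehyde potassium salt | [K+].[O-]/C=C/C=C/C=O | starting material
22 | (2E,4E)-5-bromopenta-2,4-dienal | Br/C=C/C=C/C=O | intermediate
23 | (2E,4E)-5-bromopenta-2,4-dienoic acid | OC(=O)/C=C/C=C/Br | intermediate
24 | (2E,4E)-5-bromopenta-2,4-dienoyl chloride | ClC(=O)/C=C/C=C/Br | intermediate
25 | cyclopentane-1,3-dione | O=C1CCC(=O)C1 | starting material
26 | 2-nitrocyclopentane-1,3-dione (drawn as enol) | OC1=C(C(=O)CC1)[N+](=O)[O-] | intermediate
27 | 2-amino-3-hydroxycyclopent-2-en-1-one hydrochloride | Cl.NC1=C(O)CCC1=O | intermediate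
28 | (2E,4E)-5-bromo-N-(2-hydroxy-5-oxocyclopent-1-en-1-yl)penta-2,4-dienamide | Br/C=C/C=C/C(=O)NC1=C(O)CCC1=O | intermediate
29 | (2E,4E,6R)-N-[(1S,5S,6R)-5-hydroxy-5-[(1E,3E,5E)-7-[(2-hydroxy-5-oxocyclopent-1-en-1-yl)amino]-7-oxohepta-1,3,5-trien-1-yl]-2,2-dimethoxy-7-oxabicyclo[4.1.0]hept-3-en-3-yl]-4,6-dimethyldeca-2,4-dienamide | CCCC[C@@H](C)/C=C(C)/C=C/C(=O)NC1=C[C@@](O)(/C=C/C=C/C=C/C(=O)NC2=C(O)CCC2=O)[C@@H]2O[C@@H]2C1(OC)OC | intermediate
30 | (2E,4E,6R)-N-[(1S,5S,6R)-5-hydroxy-5-[(1E,3E,5E)-7-[(2-hydroxy-5-oxocyclopent-1-en-1-yl)amino]-7-oxohepta-1,3,5-trien-1-yl]-2-oxo-7-oxabicyclo[4.1.0]hept-3-en-3-yl]-4,6-dimethyldeca-2,4-dienamide | CCCC[C@@H](C)/C=C(C)/C=C/C(=O)NC1=C[C@@](O)(/C=C/C=C/C=C/C(=O)NC2=C(O)CCC2=O)[C@@H]2O[C@@H]2C1=O | target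

## Step count and risk

Total step count: 24.
Longest linear sequence: 15 steps (steps 1–10, 14, 15, 16, 23, 24).

The three steps most likely to fail:

**Step 13 (asymmetric epoxidation).** The deprotonated vinylogous carbamate is a sluggish acceptor, and the yield, ee and facial sense with the cinchoninium salt are the least secure points of the route. Fallback: set out from 16 and acylate first, using LiOt-Bu and then 12 in THF, to give tert-butyl N-(6,6-dimethoxy-3-oxocyclohexa-1,4-dien-1-yl)-N-[(2E,4E,6R)-4,6-dimethyldeca-2,4-dienoyl]carbamate F1. TFA in CH2Cl2 then gives (2E,4E,6R)-N-(6,6-dimethoxy-3-oxocyclohexa-1,4-dien-1-yl)-4,6-dimethyldeca-2,4-dienamide F2. Epoxidation of F2 (the same phase-transfer system, or Ph3COOH with NaN(SiMe3)2 and a dialkyl tartrate as stoichiometric controller) now gives the wrong-face product as a diastereomer, not an enantiomer, which is removed by chromatography or crystallisation. The fallback comes back to the route at 19.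

**Step 16 (vinyllithium addition).** The amide N–H consumes reagent, and its anion lowers the electrophilicity of the ketone; the stannylvinyllithium is also bulky and basic. Fallback: set out from 19 and add the small, less basic ethynylmagnesium bromide (excess, THF, −78 → 0 °C), again anti to the oxirane, to give (2E,4E,6R)-N-[(1S,5R,6R)-5-ethynyl-5-hydroxy-2,2-dimethoxy-7-oxabicyclo[4.1.0]hept-3-en-3-yl]-4,6-dimethyldeca-2,4-dienamide F3. Hydrostannylation of F3 catalysed by PdCl2(PPh3)2 with Bu3SnH (THF, 0 °C) places tin at the distal carbon with E geometry, and the fallback comes back to the route at 20.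

**Step 24 (final ketal hydrolysis).** The polar, acid-sensitive product may be degraded or retained on the clay. Fallback: set out from 20 and hydrolyse the ketal before the coupling (K10, CH2Cl2, rt) to give (2E,4E,6R)-N-[(1S,5R,6R)-5-hydroxy-2-oxo-5-[(E)-2-(tributylstannyl)ethenyl]-7-oxabicyclo[4.1.0]hept-3-en-3-yl]-4,6-dimethyldeca-2,4-dienamide F4. Stille coupling of F4 with 28 (PdCl2(MeCN)2, DMF, rt) is then the last, neutral step, and the fallback comes back to the route at 30.

## Further compounds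

F1 | step 13 | tert-butyl N-(6,6-dimethoxy-3-oxocyclohexa-1,4-dien-1-yl)-N-[(2E,4E,6R)-4,6-dimethyldeca-2,4-dienoyl]carbamate | CCCC[C@@H](C)/C=C(C)/C=C/C(=O)N(C(=O)OC(C)(C)C)C1=CC(=O)C=CC1(OC)OC
F2 | step 13 | (2E,4E,6R)-N-(6,6-dimethoxy-3-oxocyclohexa-1,4-dien-1-yl)-4,6-dimethyldeca-2,4-dienamide | CCCC[C@@H](C)/C=C(C)/C=C/C(=O)NC1=CC(=O)C=CC1(OC)OC
F3 | step 16 | (2E,4E,6R)-N-[(1S,5R,6R)-5-ethynyl-5-hydroxy-2,2-dimethoxy-7-oxabicyclo[4.1.0]hept-3-en-3-yl]-4,6-dimethyldeca-2,4-dienamide | CCCC[C@@H](C)/C=C(C)/C=C/C(=O)NC1=C[C@@](O)(C#C)[C@@H]2O[C@@H]2C1(OC)OC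
F4 | step 24 | (2E,4E,6R)-N-[(1S,5R,6R)-5-hydroxy-2-oxo-5-[(E)-2-(tributylstannyl)ethenyl]-7-oxabicyclo[4.1.0]hept-3-en-3-yl]-4,6-dimethyldeca-2,4-dienamide | CCCC[C@@H](C)/C=C(C)/C=C/C(=O)NC1=C[C@@](O)(/C=C/[Sn](CCCC)(CCCC)CCCC)[C@@H]2O[C@@H]2C1=O
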